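The summer run peaked at about 16% of the substrate charged, the spring run at about 38%. Both held 26 mM of substrate, as your flask does, but they differ in partner.

| flask | substrate | partner | capture agent | remark | time |
|---|---|---|---|---|---|
| summer | 26 mM | 14 mM | 1.3 mM | run made earlier |  |
| spring | 26 mM | 57 mM | 1.3 mM | run made earlier |  |
| winter | 39 mM | 28.6 mM | 1.3 mM | run made earlier |  |
| flask | 26 mM | 28.6 mM | 1.30 mM |  | 3.0 d |

- summer (time / h: target / %): 6.00: 7; 12.0: 15; 20.0: 16; 40.0: 16
- spring (time / h: target / %): 6.00: 27; 12.0: 36; 20.0: 38; 40.0: 30
- winter (time / h: target / %): 6.00: 12; 12.0: 18; 20.0: 24; 40.0: 21

(standard deviation of a reading: 1.5 percentage points)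

* the best time, 3.0 d at the latest, for target
* the amount of target, in percent of the substrate charged, at that time

- what may be going on: substrate <-> open intermediate; 2 second intermediate -> homo product; target <-> isomer of the product; partner -> second intermediate; open intermediate + second intermediate -> target; second intermediate + capture agent -> trapped intermediate

Fold the charges into one number, the partner equivalents 1.10, partner charged over substrate charged. Target forms from one open intermediate, which comes from substrate, and one second intermediate, which comes from partner, so one equivalent is the even match, the zero of your scale. Your flask sits just above it. Summer sits below at 0.538, spring above at 2.19.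

Draw a line through those two peaks, in ln(equivalents):

slope = 16 percentage points per unit of ln(equivalents)

peak = 16% + slope × ln(1.10/0.538) = 27.2%

Now test it. Winter, at 0.733, should give 20.8%, but it read 24%. That gap of 3.2 points stands against a scatter of 1.5 points, so one number is not quite enough for winter, which holds more substrate than the line's two runs. Your flask keeps the substrate of the line, so you keep 27.2%. The highest spring and winter readings stand at 20.0 h, so you look for your best time near there.

The forecast says 27% at 0.8 d: “Yield is governed mainly by partner”. It interpolates between the same two peaks, so its amount is no check on mine.

The flask gives 28.0% at 0.932 d, later than the forecast.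

    substrate ⇌ open intermediate (K = 0.400, k = 0.700 /h)
    2 second intermediate → homo product (k = 32.0 /M/h)
    target ⇌ isomer of the product (K = 2.30, k = 0.0690 /h)
    partner → second intermediate (k = 0.0660 /h)
    open intermediate + second intermediate → target (k = 57.0 /M/h)
    second intermediate + capture agent → trapped intermediate (k = 4.80 /M/h)

The line at 1.10 equivalents stands 0.80 points below the flask. At 110 mM of partner, 4.23 equivalents, it gives 48.3%, and that neighbour reaches 46.7%. In your flask, the half-life of target by its forward step to the isomer of the product alone is 0.42 d, short against the 3.0 d allowed. By 3.00 d the flask holds 23.4% of target and 49.5% of the isomer of the product.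

(The earlier runs and the new flask were computed on assumed constants; noise was put on by code.)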